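(All runs are calculated for substances that don't exist; noise was put on by code.)

| flask | substrate | partner | protic impurity | free catalyst | second catalyst | temperature | remark | time |
|---|---|---|---|---|---|---|---|---|
| midnight | 0.92 M | 1.2 M | 0.276 M | 15 mM | 14 mM | 80 °C | the very flask that is asked about, followed so far |  |
| dawn | 0.92 M | 1.2 M | 0.276 M | 15 mM | 9.4 mM | 75 °C | run made earlier |  |
| flask | 0.92 M | 1.20 M | 0.276 M | 15 mM | 14 mM | 80 °C |  | 40 min |

- midnight (time / min: target / %): 2.00: 45.3; 4.00: 61.6; 6.00: 66.6; 12.0: 69.3; 25.0: 69.5
- dawn (time / min: target / %): 0.667: 11.7; 2.00: 35.5; 4.00: 52.6; 6.00: 59.8; 8.00: 62.6

(readings scatter by 0.3 percentage points)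

- ochre: at 40 min raise the temperature by 10 K, then wait 12 min
- red: at 40 min add free catalyst, 100 % of the amount charged, then wait 12 min
- grey: change nothing and wait 12 min more
- green: at 40 min add partner, 50.0 % of the amount charged, then wait 12 min
- amber: at 40 min take out 90 % of the target then present, then wait 12 min

- target taken out counts as made
- what may be going on: substrate + free catalyst -> free catalyst + intermediate; partner + second catalyst + intermediate -> second catalyst + target; partner + protic impurity -> quenched reagent; intermediate -> side product
- "the catalyst" is free catalyst with its forms; second catalyst is a second catalyst
- additions bring no volume worth counting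

1. target, in percent of the substrate first charged, at 40 min
2. which option adds most target ("none" when 2 percentage points or less is all one gets) (ochre / red / grey / green / amber / none)
3. target present, with what was taken out counted in, in percent of the substrate first charged, after red
4. target present, with what was taken out counted in, in percent of the substrate first charged, after green

1. Slowness comes first: the options at 40 min have substrate to work on if the midnight flask is slow enough to still hold some.

2. Free catalyst comes out of the substrate step unchanged. With its amount steady the rate is k·c_substrate, a pseudo-first-order loss, and integration gives c_substrate falling as exp(−k·t). Taking the intermediate as short-lived, the gap between target and its final level falls the same way.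

3. In the midnight run, against the reading at 25.0 min, the gap is 24 percentage points at 2.00 min and 2.9 points at 6.00 min, which reads as 0.530 min⁻¹. This is the closing constant, the first-order constant with which the gap to the final level shrinks. It gives a half-life of 1.31 min.

4. The dawn run, at 75 °C with 9.4 mM of second catalyst, has the same substrate and free catalyst. The rises between its readings shrink with 0.452 min⁻¹, so it closes more slowly than midnight. Extended by that constant, the dawn run levels off near 64.5 %, lower than the 69.5 % of midnight. Height is the share of intermediate reaching target, and that share reads smaller in the dawn run, which differs from midnight in two settings: less second catalyst and a lower temperature.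

5. My reckoning: 40 min is 30.5 half-lives, so the midnight flask is reckoned to keep a fraction <0.001 % of its substrate, far under the margin 2 points. I commit to 69.5 % for now, to no useful option, and to the same figure after red and after green.

6. The forecast gives now 69.5 %, best none, g2 69.5 % and g4 69.5 %, holding that “substrate and intermediate are gone, and the rest became side product”.

7. The flask gives now 69.5 %, best none, g2 69.5 % and g4 69.5 %.

    substrate + free catalyst → free catalyst + intermediate (k = 0.580 M⁻¹ s⁻¹, Ea = 50.0 kJ mol⁻¹)
    partner + second catalyst + intermediate → second catalyst + target (k = 6.40 M⁻² s⁻¹, Ea = 56.0 kJ mol⁻¹)
    partner + protic impurity → quenched reagent (k = 0.0230 M⁻¹ s⁻¹, Ea = 60.0 kJ mol⁻¹)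
    intermediate → side product (k = 0.0230 s⁻¹, Ea = 92.0 kJ mol⁻¹)
    (constants at 80 °C)

The midnight flask and the forecast agree on the step that carried the weight: substrate stands at 0 % at 40.0 min. The neighbouring flask changes one setting, second catalyst at 0.0056 M against 14 mM, and the substrate step holds no second catalyst. So the closing constant 0.530 min⁻¹ is carried over to the neighbouring flask, and the same fraction <0.001 % is reckoned for 40 min. The neighbouring flask shows substrate at 0 % at 40.0 min, so it too has stopped, but lower: target 52.1 %, side product 47.9 %.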